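I started from slowness: was anything in these flasks slow against 25 min?

| flask | starting material | protic impurity | remark | time |
|---|---|---|---|---|
| south | 1.6 M | 1.1 M | run made earlier |  |
| south-west | 1.6 M | 2.7 M | run made earlier |  |
| cedar | 1.6 M | 2.00 M |  | 25 min |
| maple | 1.6 M | 0.800 M |  | 25 min |

| run | time / min | target / % | starting material / % |
|---|---|---|---|
| south | 4.00 | 90.5 | 0.5 |
| south | 8.00 | 88.5 | 0 |
| south | 10.0 | 89.4 | 0 |
| south | 15.0 | 89.5 | 0 |
| south | 20.0 | 89.6 | 0.4 |
| south | 25.0 | 90.0 | 0 |
| south-west | 1.33 | 77.7 | 15.2 |
| south-west | 4.00 | 88.1 | 0.5 |
| south-west | 8.00 | 88.7 | 0.6 |
| south-west | 10.0 | 88.1 | 1.2 |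
| south-west | 15.0 | 87.6 | 0 |
| south-west | 20.0 | 89.1 | 0 |
| south-west | 25.0 | 88.6 | 0.9 |

(standard deviation of a reading: 0.5 percentage points)

- the numbers in the tables scatter by 0.5 percentage points (one standard deviation)

1. which of the two there is more of at the end, cedar (target / isomer of the product)
2. which of the two there is more of at the end, maple (target / isomer of the product)
3. how much target is there at the end, in percent of the starting material charged: cedar
4. how much target is there at the end, in percent of the starting material charged: maple

1. Fastest rung. In south-west, starting material fell to 15.2% at 1.33 min. Read as first-order decay, that is a half-life of 0.489 min, far shorter than 25 min.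

2. Next rung. By 4.00 min target stood on a plateau in both earlier runs. The readings from then on average 89.6% in south and 88.4% in south-west.

3. Last rung. South-west target moved 0.5 percentage points between 4.00 min and 25.0 min, about the scatter, so I read no drift and took the plateau as the end state.

4. As read, the plateaus of south and south-west, both charged with 1.6 M of starting material, differ by 1.2 points per equivalent, and I call this the toll: target given up per unit of c(protic impurity)/c(starting material).

5. From south, the toll gave me 88.9% for cedar and 89.8% for maple. Cedar's missing 11.1% caps the isomer of the product, so target is more, and likewise in maple.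

6. Second round. If each lost unit of target took one of impurity, I reckoned that cedar's impurity fell by a share of its charge equal to the toll, 1.22%. So I held c(protic impurity) constant and treated the loss as pseudo-first-order, and the correction is 0.019 points, far below the scatter.

The forecast gave target for cedar and target for maple, with 88.9% and 89.7%, where my maple figure was 89.8%, and called target “a stable end product”.

The flasks gave target at 88.8% in cedar, with 8.97% isomer of the product, and target at 90.0% in maple, with 9.09% isomer.

    starting material → target, rate k1*[starting material]/(1 + ([starting material]/sat1)) (1.13 M, k = 0.0379 s⁻¹)
    starting material + protic impurity → quenched substrate (k = 2.59 × 10⁻⁴ L mol⁻¹ s⁻¹)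
    target ⇌ isomer of the product (K = 0.101, k = 0.00195 s⁻¹)

The neighbour is cedar with protic impurity cut to 0.80 M, which is 0.500 equiv instead of 1.25. Adding the toll for that step to cedar's result, I reckoned 89.7% of target. The neighbour ended at 90.0% target and 9.09% isomer of the product, with 0% of its starting material and 98% of its protic impurity left.

The earlier runs and the new flask come from a simulation with made-up constants; noise was put on by code.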